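**Plan**
1. Retrosynthesis: the two MOM ethers and then the C4 angelate are removed first; the oxepine is then cut at O1–C2 and C5–C4 in one stroke, giving an arene fragment and a C6 β,γ-epoxy aldehyde.
2. Enabling feature: O1 and C5 sit on the adjacent ring carbons C9a/C5a as a 1,4-pair of nucleophilic sites (phenoxide O, α-styryl carbon). C4 (carbinol = aldehyde carbon) and C2 (ring-O carbon next to C(CH3)2OH = opened trisubstituted epoxide) are a 1,3-pair of electrophilic sites. The 1-benzoxepine ring is therefore a (4+3) annulation.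
3. Forward, arene: 2,4-dihydroxy-3-methylbenzaldehyde → MOM ethers → Dakin → ortho-formylation → alkyne → Markovnikov hydroalumination/iodination → O1 acetate.
4. Forward, C6 unit: 4-methylpent-3-en-1-ol → Shi epoxidation → Dess–Martin oxidation.
5. Union: asymmetric Ni/Cr coupling forms C5–C4, then the unmasked phenoxide closes the oxepine at C2 in the same flask; angeloylation and MOM removal finish the route.
6. Stereochemistry: C2 comes from the Shi epoxide (R), inverted to S in the ring closure; C4 (R) comes from the chiral Cr–sulfonamide complex; the Z-ester comes from angelic acid under non-isomerising conditions.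

Key step: step 9

Remark: both chiral reagents are assumed to follow their usual sense of induction (D-fructose-derived Shi ketone → (R) at the CH carbon of a 2-methylalk-2-ene; (S)-oxazoline–sulfonamide/Cr → Si-face addition giving the (R)-carbinol); if a test run shows the opposite sense for either, its enantiomer is used.

**Step 1**
Reactants: 1 2,4-dihydroxy-3-methylbenzaldehyde
Product: 2 2,4-bis(methoxymethoxy)-3-methylbenzaldehyde
Conditions: NaH (2.4 equiv), MOMCl (2.4 equiv), DMF, 0 °C → rt
Reagents that add atoms: chloromethyl methyl ether (MOMCl), COCCl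
Why: Williamson-type O-alkylation of both phenoxides should give the bis-MOM ether, NaH breaking the hydrogen bond of the 2-OH to the aldehyde.

**Step 2**
Reactants: 2 2,4-bis(methoxymethoxy)-3-methylbenzaldehyde
Product: 4 2,4-bis(methoxymethoxy)-3-methylphenol, via aryl formate 3 (not isolated)
Conditions: mCPBA, NaHCO3, CH2Cl2, 0 °C → rt; then K2CO3, MeOH, rt
Reagents that add atoms: mCPBA (3-chloroperoxybenzoic acid), OOC(=O)c1cccc(Cl)c1
Why: Dakin-type Baeyer–Villiger oxidation, in which the electron-rich aryl group migrates, should give the formate, and methanolysis then frees the phenol that becomes O1.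

**Step 3**
Reactants: 4 2,4-bis(methoxymethoxy)-3-methylphenol
Product: 5 2-hydroxy-3,5-bis(methoxymethoxy)-4-methylbenzaldehyde
Conditions: MgCl2, Et3N, (CH2O)n, MeCN, reflux
Reagents that add atoms: paraformaldehyde (as formaldehyde), C=O
Why: Magnesium-phenoxide-directed ortho-formylation (Casnati–Skattebøl) reacts only ortho to the free OH, and the single free ortho position is the future C5a.

**Step 4**
Reactants: 5 2-hydroxy-3,5-bis(methoxymethoxy)-4-methylbenzaldehyde
Product: 6 6-ethynyl-2,4-bis(methoxymethoxy)-3-methylphenol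
Conditions: dimethyl (1-diazo-2-oxopropyl)phosphonate (2 equiv), K2CO3, MeOH, rt
Reagents that add atoms: dimethyl (1-diazo-2-oxopropyl)phosphonate, CC(=O)C(=[N+]=[N-])P(=O)(OC)OC
Why: Ohira–Bestmann (Seyferth–Gilbert) homologation under carbonate/methanol should convert the salicylaldehyde into the terminal alkyne without protecting the phenol.

**Step 5**
Reactants: 6 6-ethynyl-2,4-bis(methoxymethoxy)-3-methylphenol
Product: 8 6-(1-iodoethenyl)-2,4-bis(methoxymethoxy)-3-methylphenol, via alkenylalane 7 (not isolated)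
Conditions: DIBAL-H (2.4 equiv), Ni(dppp)Cl2 (3 mol %), THF, 0 °C → rt; then I2, THF, −78 → 0 °C; aq. Rochelle salt
Reagents that add atoms: iodine, II
Why: Ni(dppp)-catalysed Markovnikov hydroalumination of an aryl acetylene should place aluminium on the aryl-bearing carbon (the phenol being held as its aluminium phenoxide), and iodinolysis of the C–Al bond then gives the 1-iodovinyl group.

**Step 6**
Reactants: 8 6-(1-iodoethenyl)-2,4-bis(methoxymethoxy)-3-methylphenol
Product: 9 6-(1-iodoethenyl)-2,4-bis(methoxymethoxy)-3-methylphenyl acetate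
Conditions: Ac2O, pyridine, DMAP (cat.), CH2Cl2, 0 °C
Reagents that add atoms: acetic anhydride, CC(=O)OC(C)=O
Why: O-acetylation masks O1 so that it can neither protonate the alkenylmetal nor bind chromium in step 9, and the acetate is removed there by simple methanolysis.

**Step 7**
Reactants: 10 4-methylpent-3-en-1-ol
Product: 11 2-[(2R)-3,3-dimethyloxiran-2-yl]ethan-1-ol
Conditions: D-fructose-derived Shi ketone (0.3 equiv), Oxone, K2CO3, Bu4NHSO4, MeCN–CH2(OMe)2/aq. borate–EDTA buffer (pH ≈ 10.5), 0 °C
Reagents that add atoms: Oxone (potassium peroxymonosulfate), [K+].[O-]S(=O)(=O)OO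
Why: Shi asymmetric epoxidation of the trisubstituted alkene through the spiro dioxirane transition state should give the (R)-epoxide, and the basic buffer prevents acid-induced cyclisation of the epoxy alcohol.

**Step 8**
Reactants: 11 2-[(2R)-3,3-dimethyloxiran-2-yl]ethan-1-ol
Product: 12 2-[(2R)-3,3-dimethyloxiran-2-yl]acetaldehyde
Conditions: Dess–Martin periodinane, NaHCO3, CH2Cl2, 0 °C; filtered and used at once as a THF solution
Reagents that add atoms: none
Why: Buffered Dess–Martin oxidation is neutral enough to give the enolisable β,γ-epoxy aldehyde without β-elimination, and the epoxide stereocentre is untouched.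

**Step 9**
Reactants: 9 6-(1-iodoethenyl)-2,4-bis(methoxymethoxy)-3-methylphenyl acetate; 12 2-[(2R)-3,3-dimethyloxiran-2-yl]acetaldehyde
Product: 15 (2S,4R)-2-(2-hydroxypropan-2-yl)-7,9-bis(methoxymethoxy)-8-methyl-5-methylidene-2,3,4,5-tetrahydro-1-benzoxepin-4-ol, via open-chain adduct 13 (not isolated), via free phenol 14 (not isolated)
Conditions: CrCl2 (3.5 equiv), (S)-N-[2-(4-isopropyl-4,5-dihydro-1,3-oxazol-2-yl)-6-methylphenyl]methanesulfonamide (3.8 equiv), Et3N (3.8 equiv), THF, rt; NiCl2 (cat.); 9 + 12, rt; then K2CO3, MeOH, 50 °C, same flask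
Reagents that add atoms: none
Why: Ni(0) inserts into the C–I bond of 9, the alkenyl group passes to Cr(III), and the alkenylchromium adds to the aldehyde of 12 inside the chiral sulfonamide–Cr complex (asymmetric Nozaki–Hiyama–Kishi coupling of a 2-halo-1-alkene), forming C5–C4 and the exocyclic methylene in 13; K2CO3/MeOH then removes the O1 acetate, and the phenoxide of 14 opens the epoxide at its secondary carbon, forming O1–C2 and releasing the tertiary alkoxide that becomes C(CH3)2OH. The closest known reaction types are the asymmetric Ni/Cr coupling of α-substituted alkenyl halides with β-oxygenated aldehydes and the base-mediated cyclisation of phenols onto a tethered 2,2-dimethyloxirane. The oxepine closes in the 7-exo-tet mode (SN2 at C2), not 8-endo at the tertiary carbon. C4 (R) is set by Si-face delivery under ligand control, matched with the intrinsic 1,3-anti preference of a β-oxygenated aldehyde, and C2 (S) results from stereospecific inversion of the (R)-epoxide carbon fixed in step 7. The step needs addition to the aldehyde in preference to the epoxide and the ester, which the low basicity and carbonyl selectivity of organochromium secures, and ring closure through O1 and not the C4 hydroxyl, which the much higher acidity of the phenol under carbonate and the strain of the competing 4-exo path secure.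

**Step 10**
Reactants: 15 (2S,4R)-2-(2-hydroxypropan-2-yl)-7,9-bis(methoxymethoxy)-8-methyl-5-methylidene-2,3,4,5-tetrahydro-1-benzoxepin-4-ol; 16 angelic acid [(2Z)-2-methylbut-2-enoic acid]
Product: 17 (2S,4R)-2-(2-hydroxypropan-2-yl)-7,9-bis(methoxymethoxy)-8-methyl-5-methylidene-2,3,4,5-tetrahydro-1-benzoxepin-4-yl (2Z)-2-methylbut-2-enoate
Conditions: 16, 2,4,6-trichlorobenzoyl chloride, Et3N, toluene, rt; then 15, 80 °C
Reagents that add atoms: none
Why: Yamaguchi-type mixed-anhydride esterification without a nucleophilic catalyst should acylate the secondary allylic C4–OH with retention, leave the tertiary alcohol free and avoid angelate-to-tiglate isomerisation.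

**Step 11**
Reactants: 17 (2S,4R)-2-(2-hydroxypropan-2-yl)-7,9-bis(methoxymethoxy)-8-methyl-5-methylidene-2,3,4,5-tetrahydro-1-benzoxepin-4-yl (2Z)-2-methylbut-2-enoate
Product: 19 (2S,4R)-7,9-dihydroxy-2-(2-hydroxypropan-2-yl)-8-methyl-5-methylidene-2,3,4,5-tetrahydro-1-benzoxepin-4-yl (2Z)-2-methylbut-2-enoate, via tris(trimethylsilyl) ether 18 (not isolated)
Conditions: TMSOTf (6 equiv), 2,2'-bipyridyl (9 equiv), CH2Cl2, 0 °C → rt; then H2O, THF, rt; aq. NaHCO3
Reagents that add atoms: none
Why: MOM-ether cleavage by silyl triflate/2,2'-bipyridyl transfers each CH2OMe unit to the pyridine base and leaves aryl silyl ethers that water hydrolyses, so no free protic acid meets the allylic Z-ester, the styrene-type alkene or the tertiary alcohol.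

**Compound list**
1 | 2,4-dihydroxy-3-methylbenzaldehyde | O=Cc1ccc(O)c(C)c1O | starting material
2 | 2,4-bis(methoxymethoxy)-3-methylbenzaldehyde | O=Cc1ccc(OCOC)c(C)c1OCOC | intermediate
3 | 2,4-bis(methoxymethoxy)-3-methylphenyl formate | O=COc1ccc(OCOC)c(C)c1OCOC | intermediate (not isolated)
4 | 2,4-bis(methoxymethoxy)-3-methylphenol | Oc1ccc(OCOC)c(C)c1OCOC | intermediate
5 | 2-hydroxy-3,5-bis(methoxymethoxy)-4-methylbenzaldehyde | O=Cc1cc(OCOC)c(C)c(OCOC)c1O | intermediate
6 | 6-ethynyl-2,4-bis(methoxymethoxy)-3-methylphenol | C#Cc1cc(OCOC)c(C)c(OCOC)c1O | intermediate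
7 | diisobutyl{1-[2-(diisobutylalumanyloxy)-3,5-bis(methoxymethoxy)-4-methylphenyl]ethenyl}alumane | C=C([Al](CC(C)C)CC(C)C)c1cc(OCOC)c(C)c(OCOC)c1O[Al](CC(C)C)CC(C)C | intermediate (not isolated)
8 | 6-(1-iodoethenyl)-2,4-bis(methoxymethoxy)-3-methylphenol | C=C(I)c1cc(OCOC)c(C)c(OCOC)c1O | intermediate
9 | 6-(1-iodoethenyl)-2,4-bis(methoxymethoxy)-3-methylphenyl acetate | C=C(I)c1cc(OCOC)c(C)c(OCOC)c1OC(C)=O | intermediate
10 | 4-methylpent-3-en-1-ol | CC(C)=CCCO | starting material
11 | 2-[(2R)-3,3-dimethyloxiran-2-yl]ethan-1-ol | OCC[C@H]1OC1(C)C | intermediate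
12 | 2-[(2R)-3,3-dimethyloxiran-2-yl]acetaldehyde | O=CC[C@H]1OC1(C)C | intermediate
13 | 6-{(3R)-4-[(2R)-3,3-dimethyloxiran-2-yl]-3-hydroxybut-1-en-2-yl}-2,4-bis(methoxymethoxy)-3-methylphenyl acetate | C=C([C@H](O)C[C@H]1OC1(C)C)c1cc(OCOC)c(C)c(OCOC)c1OC(C)=O | intermediate (not isolated)
14 | 6-{(3R)-4-[(2R)-3,3-dimethyloxiran-2-yl]-3-hydroxybut-1-en-2-yl}-2,4-bis(methoxymethoxy)-3-methylphenol | C=C([C@H](O)C[C@H]1OC1(C)C)c1cc(OCOC)c(C)c(OCOC)c1O | intermediate (not isolated)
15 | (2S,4R)-2-(2-hydroxypropan-2-yl)-7,9-bis(methoxymethoxy)-8-methyl-5-methylidene-2,3,4,5-tetrahydro-1-benzoxepin-4-ol | C=C1c2cc(OCOC)c(C)c(OCOC)c2O[C@H](C(C)(C)O)C[C@H]1O | intermediate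
16 | angelic acid, (2Z)-2-methylbut-2-enoic acid | C/C=C(/C)C(=O)O | starting material
17 | (2S,4R)-2-(2-hydroxypropan-2-yl)-7,9-bis(methoxymethoxy)-8-methyl-5-methylidene-2,3,4,5-tetrahydro-1-benzoxepin-4-yl (2Z)-2-methylbut-2-enoate | C=C1c2cc(OCOC)c(C)c(OCOC)c2O[C@H](C(C)(C)O)C[C@H]1OC(=O)/C(C)=C\C | intermediate
18 | (2S,4R)-8-methyl-5-methylidene-7,9-bis(trimethylsilyloxy)-2-[2-(trimethylsilyloxy)propan-2-yl]-2,3,4,5-tetrahydro-1-benzoxepin-4-yl (2Z)-2-methylbut-2-enoate | C=C1c2cc(O[Si](C)(C)C)c(C)c(O[Si](C)(C)C)c2O[C@H](C(C)(C)O[Si](C)(C)C)C[C@H]1OC(=O)/C(C)=C\C | intermediate (not isolated)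
19 | (2S,4R)-7,9-dihydroxy-2-(2-hydroxypropan-2-yl)-8-methyl-5-methylidene-2,3,4,5-tetrahydro-1-benzoxepin-4-yl (2Z)-2-methylbut-2-enoate | C=C1c2cc(O)c(C)c(O)c2O[C@H](C(C)(C)O)C[C@H]1OC(=O)/C(C)=C\C | target

**Step count**
Total: 11 steps. Longest linear sequence: 9 steps (steps 1–6, 9, 10, 11); steps 7–8 form the convergent branch.

**Steps most likely to fail**

Step 9. The enolisable β,γ-epoxy aldehyde may be lost by base-induced β-elimination before it couples. The chromium(III) salts may assist attack of the new C4 oxygen or of chloride on the epoxide. Facial control at C4 may be weak. The fallback sets out from 8 and 11 and returns at 15; it forms the aryl ether bond first and closes the ring by C–C bond formation. The caesium phenoxide of 8 (Cs2CO3, DMF, 70 °C) should open the epoxide of 11 at its secondary carbon with inversion to give (3S)-3-[6-(1-iodoethenyl)-2,4-bis(methoxymethoxy)-3-methylphenoxy]-4-methylpentane-1,4-diol F1. TEMPO/PhI(OAc)2 should oxidise this 1,4-diol to the γ-lactone (4S)-4-[6-(1-iodoethenyl)-2,4-bis(methoxymethoxy)-3-methylphenoxy]-5,5-dimethyloxolan-2-one F2. Iodine–lithium exchange (t-BuLi, THF, −100 °C) followed by intramolecular acylation by the lactone (Parham-type cyclisation) should close the oxepine as (2S)-2-(2-hydroxypropan-2-yl)-7,9-bis(methoxymethoxy)-8-methyl-5-methylidene-2,3-dihydro-1-benzoxepin-4(5H)-one F3. Corey–Bakshi–Shibata reduction with the (S)-methyl oxazaborolidine and BH3·SMe2 should then set C4 (R) and give 15.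

Step 5. The aluminium hydride may add with the wrong regiochemistry (β-alkenylalane), the alkyne C–H may be deprotonated instead, or the electron-rich ring may be iodinated during the quench. The fallback sets out from 5 and returns at 8; it makes the 1-iodovinyl group from a methyl ketone. Addition of MeMgBr (2.5 equiv, THF) to 5 should give 6-(1-hydroxyethyl)-2,4-bis(methoxymethoxy)-3-methylphenol F4. MnO2 (CH2Cl2) should oxidise the benzylic alcohol to 1-[2-hydroxy-3,5-bis(methoxymethoxy)-4-methylphenyl]ethan-1-one F5. Hydrazine hydrate in ethanol should give the hydrazone 6-[(1E)-1-hydrazinylideneethyl]-2,4-bis(methoxymethoxy)-3-methylphenol F6. Iodine and tetramethylguanidine in THF at 0 °C (Barton vinyl iodide synthesis) should then give 8.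

Step 11. Under the silyl triflate the allylic angelate may ionise or transpose, the Z-ester may isomerise, or the tertiary silyl ether may not be released cleanly. The fallback sets out from 15 and returns at 19; it moves the MOM cleavage ahead of the esterification and ends with a fluoride deprotection. The same TMSOTf/2,2'-bipyridyl/water treatment applied to 15 should give (2S,4R)-2-(2-hydroxypropan-2-yl)-8-methyl-5-methylidene-2,3,4,5-tetrahydro-1-benzoxepine-4,7,9-triol F7. TBSCl (2.2 equiv) with Et3N in CH2Cl2 at 0 °C should silylate only the two phenols to give (2S,4R)-7,9-bis(tert-butyldimethylsilyloxy)-2-(2-hydroxypropan-2-yl)-8-methyl-5-methylidene-2,3,4,5-tetrahydro-1-benzoxepin-4-ol F8. Mixed-anhydride angeloylation as in step 10 should give (2S,4R)-7,9-bis(tert-butyldimethylsilyloxy)-2-(2-hydroxypropan-2-yl)-8-methyl-5-methylidene-2,3,4,5-tetrahydro-1-benzoxepin-4-yl (2Z)-2-methylbut-2-enoate F9. TBAF buffered with AcOH (THF, 0 °C) should then give 19.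

**Further compounds**
F1 | step 9 | (3S)-3-[6-(1-iodoethenyl)-2,4-bis(methoxymethoxy)-3-methylphenoxy]-4-methylpentane-1,4-diol | C=C(I)c1cc(OCOC)c(C)c(OCOC)c1O[C@H](C(C)(C)O)CCO
F2 | step 9 | (4S)-4-[6-(1-iodoethenyl)-2,4-bis(methoxymethoxy)-3-methylphenoxy]-5,5-dimethyloxolan-2-one | C=C(I)c1cc(OCOC)c(C)c(OCOC)c1O[C@H]1CC(=O)OC1(C)C
F3 | step 9 | (2S)-2-(2-hydroxypropan-2-yl)-7,9-bis(methoxymethoxy)-8-methyl-5-methylidene-2,3-dihydro-1-benzoxepin-4(5H)-one | C=C1c2cc(OCOC)c(C)c(OCOC)c2O[C@H](C(C)(C)O)CC1=O
F4 | step 5 | 6-(1-hydroxyethyl)-2,4-bis(methoxymethoxy)-3-methylphenol (racemic) | CC(O)c1cc(OCOC)c(C)c(OCOC)c1O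
F5 | step 5 | 1-[2-hydroxy-3,5-bis(methoxymethoxy)-4-methylphenyl]ethan-1-one | CC(=O)c1cc(OCOC)c(C)c(OCOC)c1O
F6 | step 5 | 6-[(1E)-1-hydrazinylideneethyl]-2,4-bis(methoxymethoxy)-3-methylphenol | C/C(=N\N)c1cc(OCOC)c(C)c(OCOC)c1O
F7 | step 11 | (2S,4R)-2-(2-hydroxypropan-2-yl)-8-methyl-5-methylidene-2,3,4,5-tetrahydro-1-benzoxepine-4,7,9-triol | C=C1c2cc(O)c(C)c(O)c2O[C@H](C(C)(C)O)C[C@H]1O
F8 | step 11 | (2S,4R)-7,9-bis(tert-butyldimethylsilyloxy)-2-(2-hydroxypropan-2-yl)-8-methyl-5-methylidene-2,3,4,5-tetrahydro-1-benzoxepin-4-ol | C=C1c2cc(O[Si](C)(C)C(C)(C)C)c(C)c(O[Si](C)(C)C(C)(C)C)c2O[C@H](C(C)(C)O)C[C@H]1O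
F9 | step 11 | (2S,4R)-7,9-bis(tert-butyldimethylsilyloxy)-2-(2-hydroxypropan-2-yl)-8-methyl-5-methylidene-2,3,4,5-tetrahydro-1-benzoxepin-4-yl (2Z)-2-methylbut-2-enoate | C=C1c2cc(O[Si](C)(C)C(C)(C)C)c(C)c(O[Si](C)(C)C(C)(C)C)c2O[C@H](C(C)(C)O)C[C@H]1OC(=O)/C(C)=C\C
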